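**Retrosynthetic overview** (carotenoid numbering: ring A = C1–C6 with the C4 hydroxyl, chain C7–C15 then C15'–C7', ring B = C1'–C6' with the C4' ketone)
1. The C14–C15 bond is cut between a C19 alkenylalane (ring A half, aluminium on C14) and a C21 (E)-alkenyl chloride (ring B half, chlorine on C15), joined by Pd/Zn cross-coupling.
2. The alkenylalane is generated in the same flask from the C18 terminal alkyne 18 (C13≡C14) by Zr-catalysed methylalumination, so the key step adds C20, fixes the 13E alkene and joins the halves.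
3. Enabling feature: C13 carries a methyl and C14 only hydrogen, so the trisubstituted C13=C14 alkene beside the bond is the retron of a terminal alkyne plus CH3–Al. Rings A and B are the same (5S,6S)-trimethylcyclohexane with the same C7–C14 chain and differ only at C4/C4', so alkyne 18 feeds both halves (C21 chloride = desilylated 18 + CH3 + (E)-1,2-dichloroethene, then oxidation at C4').
4. Alkyne 18 comes from the ring enyne (C9≡C10) by the same methylalumination/cross-coupling with an (E)-iodoenyne (C11–C14).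
5. No ring is closed: both rings come from one bought cyclohexenone. C6 is set by Rh/(R)-BINAP conjugate addition of an enynylzirconium to the derived 2,5-dienone, C5 by trans-selective enolate methylation, C4 by axial hydride attack.

Key step: step 15

Remark: the face selectivity of step 4 is assigned by analogy with Rh/BINAP additions to cyclohex-2-enone, where (S)-BINAP gives (S)-3-substituted cyclohexanones, hence (R)-BINAP; all polyenes are handled under argon with exclusion of light.

**Route**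

Step 1
Reactants: 1 4,4-dimethylcyclohex-2-en-1-one
Product: 2 4,4-dimethylcyclohexa-2,5-dien-1-one
Conditions: DDQ (1.3 equiv), 1,4-dioxane, reflux
Reagents that add atoms: none
Why: DDQ dehydrogenation of an enolisable ketone can place the new double bond only at C5=C6 because C4 is quaternary, which should give the cross-conjugated dienone.

Step 2
Reactants: 3 1,4-bis(trimethylsilyl)buta-1,3-diyne
Product: 5 buta-1,3-diyn-1-yl(trimethyl)silane, via lithium diynide 4 (not isolated)
Conditions: MeLi·LiBr (1.0 equiv), Et2O, 23 °C; then H2O, 0 °C; used as a THF solution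
Reagents that add atoms: none
Why: Methyllithium attacks one silicon of the bis-silyl diyne (monodesilylation) to release the lithium diynide, whose charge protects the second C–Si bond, and protonation on quench gives the terminal diyne.

Step 3
Reactants: 5 buta-1,3-diyn-1-yl(trimethyl)silane
Product: 6 chlorobis(cyclopentadienyl)[(1E)-4-(trimethylsilyl)but-1-en-3-yn-1-yl]zirconium
Conditions: Cp2Zr(H)Cl (1.0 equiv), THF, 23 °C, argon, dark; kept as a THF stock solution and divided the same day between steps 4 and 5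
Reagents that add atoms: chlorobis(cyclopentadienyl)hydridozirconium Cp2Zr(H)Cl, [H][Zr](Cl)(C1C=CC=C1)C1C=CC=C1
Why: Syn-hydrozirconation (Schwartz hydrozirconation) of the terminal triple bond, which is less hindered than the silylated one, places zirconium on the terminal carbon and should give the (E)-alkenylzirconocene chloride, a species stable enough in THF under argon to be prepared once and used in two portions.

Step 4
Reactants: 6 chlorobis(cyclopentadienyl)[(1E)-4-(trimethylsilyl)but-1-en-3-yn-1-yl]zirconium; 2 4,4-dimethylcyclohexa-2,5-dien-1-one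
Product: 8 (5R)-4,4-dimethyl-5-[(1E)-4-(trimethylsilyl)but-1-en-3-yn-1-yl]cyclohex-2-en-1-one, via zirconium dienolate 7 (not isolated)
Conditions: 6 (1.5 equiv, THF solution), 2 (1.0 equiv), [Rh(cod)(MeCN)2]BF4 (5 mol %), (R)-BINAP (6 mol %), THF, 23 °C; then H2O
Reagents that add atoms: none
Why: The (E)-alkenylzirconium enters a Rh/BINAP-catalysed asymmetric conjugate addition to the cyclic enone (zirconium variant of the Hayashi–Miyaura reaction) in which the chiral ligand selects the face of the β-carbon and so sets the one new stereocentre (later C6 and C6'), while the metal dienolate formed cannot accept a second alkenyl group before it is protonated on work-up.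

Step 5
Reactants: 6 chlorobis(cyclopentadienyl)[(1E)-4-(trimethylsilyl)but-1-en-3-yn-1-yl]zirconium
Product: 9 [(3E)-4-iodobut-3-en-1-yn-1-yl](trimethyl)silane
Conditions: 6 (THF solution), I2 (1.05 equiv), THF, 0 °C, dark
Reagents that add atoms: iodine, II
Why: Iodinolysis of the C–Zr bond proceeds with retention of the alkene geometry (hydrozirconation–iodination sequence) and should give the (E)-iodoenyne that serves as the four-carbon unit C11–C14.

Step 6
Reactants: 8 (5R)-4,4-dimethyl-5-[(1E)-4-(trimethylsilyl)but-1-en-3-yn-1-yl]cyclohex-2-en-1-one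
Product: 11 (5S,6S)-4,4,6-trimethyl-5-[(1E)-4-(trimethylsilyl)but-1-en-3-yn-1-yl]cyclohex-2-en-1-one, via lithium dienolate 10 (not isolated)
Conditions: LDA (1.1 equiv), THF, −78 °C; MeI (3 equiv), DMPU (2 equiv), −78 → −30 °C
Reagents that add atoms: iodomethane, CI
Why: Kinetic α'-deprotonation of the enone (C6 is the only enolisable carbon, C4 being quaternary) and alkylation of the lithium dienolate anti to the neighbouring alkenyl group should give the 5,6-trans product by substrate control, and since this diequatorial arrangement is also the thermodynamic one, any cis isomer is corrected by the base treatment in step 8.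

Step 7
Reactants: 11 (5S,6S)-4,4,6-trimethyl-5-[(1E)-4-(trimethylsilyl)but-1-en-3-yn-1-yl]cyclohex-2-en-1-one
Product: 12 (2S,3S)-2,4,4-trimethyl-3-[(1E)-4-(trimethylsilyl)but-1-en-3-yn-1-yl]cyclohexan-1-one
Conditions: [(Ph3P)CuH]6 (0.25 equiv), THF, H2O (5 equiv), 23 °C
Reagents that add atoms: none
Why: Phosphine-stabilised copper hydride delivers hydride to the β-carbon of the enone (chemoselective conjugate reduction) and the copper enolate is protonated by water, while the unactivated silyl enyne and both stereocentres are left untouched.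

Step 8
Reactants: 12 (2S,3S)-2,4,4-trimethyl-3-[(1E)-4-(trimethylsilyl)but-1-en-3-yn-1-yl]cyclohexan-1-one
Product: 14 (1S,2S,3S)-3-[(1E)-but-1-en-3-yn-1-yl]-2,4,4-trimethylcyclohexan-1-ol, via terminal enyne ketone 13 (not isolated)
Conditions: K2CO3 (0.3 equiv), MeOH, 23 °C; then NaBH4 (1.0 equiv), −40 → 0 °C
Reagents that add atoms: none
Why: Carbonate-catalysed methanolysis cleaves the alkynyl C–Si bond and equilibrates C2 to the trans ketone, and NaBH4 then attacks the locked chair (methyl and alkenyl equatorial, no syn-axial group at C3 or C5) along the axial trajectory to give mainly the equatorial (1S) alcohol by substrate control, the minor epimer being removed by chromatography.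

Step 9
Reactants: 14 (1S,2S,3S)-3-[(1E)-but-1-en-3-yn-1-yl]-2,4,4-trimethylcyclohexan-1-ol
Product: 15 tert-butyl{[(1S,2S,3S)-3-[(1E)-but-1-en-3-yn-1-yl]-2,4,4-trimethylcyclohexyl]oxy}dimethylsilane
Conditions: TBSCl (1.5 equiv), imidazole (3 equiv), DMF, 23 °C
Reagents that add atoms: tert-butyldimethylsilyl chloride, CC(C)(C)[Si](C)(C)Cl
Why: Standard silylation of a secondary alcohol, which provides the ring A oxygen in the protected form that the key step needs.

Step 10
Reactants: 15 tert-butyl{[(1S,2S,3S)-3-[(1E)-but-1-en-3-yn-1-yl]-2,4,4-trimethylcyclohexyl]oxy}dimethylsilane; 9 [(3E)-4-iodobut-3-en-1-yn-1-yl](trimethyl)silane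
Product: 17 tert-butyldimethyl{[(1S,2S,3S)-2,4,4-trimethyl-3-[(1E,3E,5E)-3-methyl-8-(trimethylsilyl)octa-1,3,5-trien-7-yn-1-yl]cyclohexyl]oxy}silane, via alkenylalane 16 (not isolated)
Conditions: Me3Al (2.0 equiv), Cp2ZrCl2 (0.25 equiv), CH2Cl2, 23 °C; volatiles removed in vacuo; THF, ZnCl2 (0.5 equiv), Pd2(dba)3 (2.5 mol %), tri(2-furyl)phosphine (10 mol %), 9 (1.1 equiv), DMF, 23 °C, dark
Reagents that add atoms: trimethylaluminium, C[Al](C)C
Why: Zr-catalysed syn-methylalumination of the terminal alkyne (Negishi carboalumination) puts the methyl C19 on C9 and aluminium on C10, and the Pd-catalysed, ZnCl2-assisted cross-coupling of this alkenylalane with the (E)-alkenyl iodide (Negishi coupling) proceeds with retention at both alkenes to give the 7E,9E,11E trienyne.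

Step 11
Reactants: 17 tert-butyldimethyl{[(1S,2S,3S)-2,4,4-trimethyl-3-[(1E,3E,5E)-3-methyl-8-(trimethylsilyl)octa-1,3,5-trien-7-yn-1-yl]cyclohexyl]oxy}silane
Product: 18 tert-butyldimethyl{[(1S,2S,3S)-2,4,4-trimethyl-3-[(1E,3E,5E)-3-methylocta-1,3,5-trien-7-yn-1-yl]cyclohexyl]oxy}silane
Conditions: K2CO3 (0.5 equiv), MeOH–THF (2:1), 23 °C, dark
Reagents that add atoms: none
Why: Carbonate-catalysed methanolysis removes only the alkynyl silyl group, the secondary silyl ether being stable to these conditions.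

Step 12
Reactants: 18 tert-butyldimethyl{[(1S,2S,3S)-2,4,4-trimethyl-3-[(1E,3E,5E)-3-methylocta-1,3,5-trien-7-yn-1-yl]cyclohexyl]oxy}silane
Product: 19 (1S,2S,3S)-2,4,4-trimethyl-3-[(1E,3E,5E)-3-methylocta-1,3,5-trien-7-yn-1-yl]cyclohexan-1-ol
Conditions: HF·pyridine, pyridine, THF, 0 → 23 °C, dark
Reagents that add atoms: none
Why: Buffered HF·pyridine cleaves the Si–O bond (silyl ether deprotection) at the robust trienyne stage, so that the portion of 18 destined for ring B carries a free hydroxyl and the later chloropentaene never meets fluoride.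

Step 13
Reactants: 19 (1S,2S,3S)-2,4,4-trimethyl-3-[(1E,3E,5E)-3-methylocta-1,3,5-trien-7-yn-1-yl]cyclohexan-1-ol; 20 (E)-1,2-dichloroethene
Product: 22 (1S,2S,3S)-3-[(1E,3E,5E,7E,9E)-10-chloro-3,7-dimethyldeca-1,3,5,7,9-pentaen-1-yl]-2,4,4-trimethylcyclohexan-1-ol, via aluminium alkoxide alkenylalane 21 (not isolated)
Conditions: Me3Al (3.2 equiv), Cp2ZrCl2 (0.25 equiv), CH2Cl2, 0 → 23 °C; volatiles removed in vacuo; THF, ZnCl2 (0.5 equiv), Pd(PPh3)4 (5 mol %), 20 (10 equiv), 23 °C, dark; aq NH4Cl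
Reagents that add atoms: trimethylaluminium, C[Al](C)C
Why: The first equivalent of Me3Al converts the hydroxyl into a dimethylaluminium alkoxide, which the Zr-catalysed syn-methylalumination (Negishi carboalumination) tolerates, the carboalumination adds C20' and fixes the 13'E alkene, and the Pd(PPh3)4-catalysed Negishi coupling with excess (E)-1,2-dichloroethene should stop after one substitution because the chlorodiene formed lacks the activating second chlorine, the E geometry of the two-carbon unit being retained and the alcohol being released on aqueous work-up.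

Step 14
Reactants: 22 (1S,2S,3S)-3-[(1E,3E,5E,7E,9E)-10-chloro-3,7-dimethyldeca-1,3,5,7,9-pentaen-1-yl]-2,4,4-trimethylcyclohexan-1-ol
Product: 23 (2S,3S)-3-[(1E,3E,5E,7E,9E)-10-chloro-3,7-dimethyldeca-1,3,5,7,9-pentaen-1-yl]-2,4,4-trimethylcyclohexan-1-one
Conditions: Dess–Martin periodinane (1.5 equiv), NaHCO3, CH2Cl2, 0 → 23 °C, dark
Reagents that add atoms: none
Why: Dess–Martin oxidation converts the secondary alcohol into the C4' ketone under buffered neutral conditions that spare the polyene, and the adjacent C5' methyl centre already has the thermodynamically preferred trans arrangement.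

Step 15
Reactants: 18 tert-butyldimethyl{[(1S,2S,3S)-2,4,4-trimethyl-3-[(1E,3E,5E)-3-methylocta-1,3,5-trien-7-yn-1-yl]cyclohexyl]oxy}silane; 23 (2S,3S)-3-[(1E,3E,5E,7E,9E)-10-chloro-3,7-dimethyldeca-1,3,5,7,9-pentaen-1-yl]-2,4,4-trimethylcyclohexan-1-one
Product: 25 (4S,5S,6S,5'S,6'S)-4-{[tert-butyl(dimethyl)silyl]oxy}-5,6,5',6'-tetrahydro-β,β-caroten-4'-one (all-E), via alkenylalane 24 (not isolated)
Conditions: 18 (1.2 equiv), Me3Al (2.0 equiv), Cp2ZrCl2 (0.25 equiv), CH2Cl2, 23 °C; all volatiles including excess Me3Al removed at 0.1 mmHg; THF, ZnCl2 (1.0 equiv), Pd(t-Bu3P)2 (5 mol %), 23 (1.0 equiv), 23 → 40 °C, argon, dark; aq NH4Cl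
Reagents that add atoms: trimethylaluminium, C[Al](C)C
Why: Cp2ZrCl2-catalysed syn-addition of CH3–Al across the C13≡C14 triple bond of 18 places the new methyl C20 on C13 and aluminium on C14 of alkenylalane 24; zerovalent palladium inserts into the C15–Cl bond of 23 with retention, ZnCl2 relays the alkenyl group from aluminium to palladium, and reductive elimination forms the C14–C15 bond. The closest known reaction type is the Negishi carboalumination/Negishi cross-coupling sequence used for retinoid and carotenoid polyenes, run here with a bulky electron-rich phosphine as is established for alkenyl chlorides with organozinc partners. No ring is closed and no stereocentre is formed; the stereochemical elements are the 13E alkene, fixed by the syn carbometalation of the terminal alkyne (aluminium goes to the CH terminus), and the 15E alkene, carried over with retention from 23. The step needs chemoselectivity for the C–Cl bond over the C4' ketone: excess Me3Al is pumped off before 23 is added, the remaining alkenylaluminium and alkenylzinc species are poor carbonyl nucleophiles, the ketone is flanked by the C5' methine, and the C4 oxygen is silylated so that no aluminium alkoxide able to transfer hydride to the ketone is present. In one operation the step adds the last carbon, completes the ninth conjugated double bond and joins the C19 and C21 halves, so that its precursors are one C18 alkyne (used for both halves of the route) and a two-carbon unit.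

Step 16
Reactants: 25 (4S,5S,6S,5'S,6'S)-4-{[tert-butyl(dimethyl)silyl]oxy}-5,6,5',6'-tetrahydro-β,β-caroten-4'-one
Product: 26 (4S,5S,6S,5'S,6'S)-4-hydroxy-5,6,5',6'-tetrahydro-β,β-caroten-4'-one (all-E), the target CNP0107241.1
Conditions: HF·pyridine, pyridine, THF, 0 → 23 °C, argon, dark
Reagents that add atoms: none
Why: Buffered HF·pyridine cleaves the secondary silyl ether (deprotection) without base, so that neither the α-methyl ketone nor the all-E nonaene should be disturbed.

**Compound list**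

1 | 4,4-dimethylcyclohex-2-en-1-one | CC1(C)CCC(=O)C=C1 | starting material
2 | 4,4-dimethylcyclohexa-2,5-dien-1-one | CC1(C)C=CC(=O)C=C1 | intermediate
3 | 1,4-bis(trimethylsilyl)buta-1,3-diyne | C[Si](C)(C)C#CC#C[Si](C)(C)C | starting material
4 | lithium 4-(trimethylsilyl)buta-1,3-diyn-1-ide | [Li]C#CC#C[Si](C)(C)C | intermediate
5 | buta-1,3-diyn-1-yl(trimethyl)silane | C#CC#C[Si](C)(C)C | intermediate
6 | chlorobis(cyclopentadienyl)[(1E)-4-(trimethylsilyl)but-1-en-3-yn-1-yl]zirconium | C[Si](C)(C)C#C/C=C/[Zr](Cl)(C1C=CC=C1)C1C=CC=C1 | intermediate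
7 | chlorobis(cyclopentadienyl)zirconium (3S)-4,4-dimethyl-3-[(1E)-4-(trimethylsilyl)but-1-en-3-yn-1-yl]cyclohexa-1,5-dien-1-olate | C[Si](C)(C)C#C/C=C/[C@H]1C=C(O[Zr](Cl)(C2C=CC=C2)C2C=CC=C2)C=CC1(C)C | intermediate
8 | (5R)-4,4-dimethyl-5-[(1E)-4-(trimethylsilyl)but-1-en-3-yn-1-yl]cyclohex-2-en-1-one | C[Si](C)(C)C#C/C=C/[C@H]1CC(=O)C=CC1(C)C | intermediate
9 | [(3E)-4-iodobut-3-en-1-yn-1-yl](trimethyl)silane | I/C=C/C#C[Si](C)(C)C | intermediate
10 | lithium (3S)-4,4-dimethyl-3-[(1E)-4-(trimethylsilyl)but-1-en-3-yn-1-yl]cyclohexa-1,5-dien-1-olate | C[Si](C)(C)C#C/C=C/[C@H]1C=C(O[Li])C=CC1(C)C | intermediate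
11 | (5S,6S)-4,4,6-trimethyl-5-[(1E)-4-(trimethylsilyl)but-1-en-3-yn-1-yl]cyclohex-2-en-1-one | C[Si](C)(C)C#C/C=C/[C@H]1[C@H](C)C(=O)C=CC1(C)C | intermediate
12 | (2S,3S)-2,4,4-trimethyl-3-[(1E)-4-(trimethylsilyl)but-1-en-3-yn-1-yl]cyclohexan-1-one | C[Si](C)(C)C#C/C=C/[C@H]1[C@H](C)C(=O)CCC1(C)C | intermediate
13 | (2S,3S)-3-[(1E)-but-1-en-3-yn-1-yl]-2,4,4-trimethylcyclohexan-1-one | C#C/C=C/[C@H]1[C@H](C)C(=O)CCC1(C)C | intermediate
14 | (1S,2S,3S)-3-[(1E)-but-1-en-3-yn-1-yl]-2,4,4-trimethylcyclohexan-1-ol | C#C/C=C/[C@H]1[C@H](C)[C@@H](O)CCC1(C)C | intermediate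
15 | tert-butyl{[(1S,2S,3S)-3-[(1E)-but-1-en-3-yn-1-yl]-2,4,4-trimethylcyclohexyl]oxy}dimethylsilane | C#C/C=C/[C@H]1[C@H](C)[C@@H](O[Si](C)(C)C(C)(C)C)CCC1(C)C | intermediate
16 | dimethyl{(1E,3E)-2-methyl-4-[(1S,2S,3S)-3-{[tert-butyl(dimethyl)silyl]oxy}-2,6,6-trimethylcyclohexyl]buta-1,3-dien-1-yl}alumane | C[Al](C)/C=C(C)/C=C/[C@H]1[C@H](C)[C@@H](O[Si](C)(C)C(C)(C)C)CCC1(C)C | intermediate
17 | tert-butyldimethyl{[(1S,2S,3S)-2,4,4-trimethyl-3-[(1E,3E,5E)-3-methyl-8-(trimethylsilyl)octa-1,3,5-trien-7-yn-1-yl]cyclohexyl]oxy}silane | C[Si](C)(C)C#C/C=C/C=C(C)/C=C/[C@H]1[C@H](C)[C@@H](O[Si](C)(C)C(C)(C)C)CCC1(C)C | intermediate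
18 | tert-butyldimethyl{[(1S,2S,3S)-2,4,4-trimethyl-3-[(1E,3E,5E)-3-methylocta-1,3,5-trien-7-yn-1-yl]cyclohexyl]oxy}silane | C#C/C=C/C=C(C)/C=C/[C@H]1[C@H](C)[C@@H](O[Si](C)(C)C(C)(C)C)CCC1(C)C | intermediate
19 | (1S,2S,3S)-2,4,4-trimethyl-3-[(1E,3E,5E)-3-methylocta-1,3,5-trien-7-yn-1-yl]cyclohexan-1-ol | C#C/C=C/C=C(C)/C=C/[C@H]1[C@H](C)[C@@H](O)CCC1(C)C | intermediate
20 | (E)-1,2-dichloroethene | Cl/C=C/Cl | starting material
21 | dimethylaluminium (1S,2S,3S)-3-[(1E,3E,5E,7E)-8-(dimethylalumanyl)-3,7-dimethylocta-1,3,5,7-tetraen-1-yl]-2,4,4-trimethylcyclohexan-1-olate | C[Al](C)/C=C(C)/C=C/C=C(C)/C=C/[C@H]1[C@H](C)[C@@H](O[Al](C)C)CCC1(C)C | intermediate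
22 | (1S,2S,3S)-3-[(1E,3E,5E,7E,9E)-10-chloro-3,7-dimethyldeca-1,3,5,7,9-pentaen-1-yl]-2,4,4-trimethylcyclohexan-1-ol | Cl/C=C/C=C(C)/C=C/C=C(C)/C=C/[C@H]1[C@H](C)[C@@H](O)CCC1(C)C | intermediate
23 | (2S,3S)-3-[(1E,3E,5E,7E,9E)-10-chloro-3,7-dimethyldeca-1,3,5,7,9-pentaen-1-yl]-2,4,4-trimethylcyclohexan-1-one | Cl/C=C/C=C(C)/C=C/C=C(C)/C=C/[C@H]1[C@H](C)C(=O)CCC1(C)C | intermediate
24 | dimethyl{(1E,3E,5E,7E)-2,6-dimethyl-8-[(1S,2S,3S)-3-{[tert-butyl(dimethyl)silyl]oxy}-2,6,6-trimethylcyclohexyl]octa-1,3,5,7-tetraen-1-yl}alumane | C[Al](C)/C=C(C)/C=C/C=C(C)/C=C/[C@H]1[C@H](C)[C@@H](O[Si](C)(C)C(C)(C)C)CCC1(C)C | intermediate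
25 | (4S,5S,6S,5'S,6'S)-4-{[tert-butyl(dimethyl)silyl]oxy}-5,6,5',6'-tetrahydro-β,β-caroten-4'-one (all-E) | CC(/C=C/C=C(C)/C=C/[C@H]1[C@H](C)[C@@H](O[Si](C)(C)C(C)(C)C)CCC1(C)C)=C\C=C\C=C(C)\C=C\C=C(C)\C=C\[C@H]1[C@H](C)C(=O)CCC1(C)C | intermediate
26 | (4S,5S,6S,5'S,6'S)-4-hydroxy-5,6,5',6'-tetrahydro-β,β-caroten-4'-one (all-E), CNP0107241.1 | CC(/C=C/C=C(C)/C=C/[C@H]1[C@H](C)[C@@H](O)CCC1(C)C)=C\C=C\C=C(C)\C=C\C=C(C)\C=C\[C@H]1[C@H](C)C(=O)CCC1(C)C | target

**Count**

Total step count: 16.
Longest linear sequence: 14 steps (3 → 5 → 6 → 8 → 11 → 12 → 14 → 15 → 17 → 18 → 19 → 22 → 23 → 25 → 26; the sequence that starts from 1 through step 1 is one step shorter).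

**Steps most likely to fail**

Step 4. The alkenyl transfer to a β-carbon that adjoins the quaternary C4 may be slow, the enantioface discrimination may be insufficient, or the rhodium alkenyl may be consumed by insertion into the silyl alkyne. The fallback replaces asymmetric catalysis by resolution. It sets out from 2 and 6: achiral CuBr·SMe2 catalysis (10 mol %, THF, 40 °C) should give the racemic enone F1. The conditions of steps 6, 7 and 8 then carry the racemate through the racemic trans-methyl enone F2 and the racemic ketone F3 to the racemic all-equatorial alcohol F4. Acylation with an immobilised lipase (from Burkholderia cepacia or CAL-B, vinyl acetate, t-BuOMe, 30 °C) is expected to acetylate the enantiomer with the R carbinol centre to the (1R,2R,3R)-acetate F5, in line with the usual preference of these lipases for secondary cyclohexanols. The unreacted (1S,2S,3S)-alcohol is compound 14, where the route is rejoined after chromatography.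

Step 15. Aluminium-bound methyl or alkenyl groups may attack or enolise the C4' ketone, or insertion into the polyenyl C–Cl bond may be slow enough for homocoupling and E/Z isomerisation to compete. The fallback introduces the carbonyl after the union. It sets out from 22 and 18: TESCl and imidazole in DMF convert 22 into the triethylsilyl ether F6. The carboalumination of 18 and the Pd(t-Bu3P)2/ZnCl2 coupling are then run with F6 in place of 23, which should give the bis-silyl ether F7. PPTS in MeOH–CH2Cl2 at 0 °C cleaves only the triethylsilyl ether to give the C4' alcohol F8, and Dess–Martin oxidation of F8 gives 25, where the route is rejoined.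

Step 8. Hydride delivery may show poor facial selectivity, equatorial attack competing with the desired axial attack. The fallback sets C4 by inversion. It sets out from 12: LiBH(s-Bu)3 (THF, −78 °C) attacks from the equatorial side and should give the axial (1R,2S,3S)-alcohol F9. A Mitsunobu reaction (4-nitrobenzoic acid, PPh3, DIAD, toluene, 0 → 23 °C) inverts the carbinol centre to the equatorial (1S,2S,3S)-4-nitrobenzoate F10. K2CO3 in MeOH then cleaves both the ester and the alkynyl silane to give 14, where the route is rejoined.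

**Further compounds**

F1 | step 4 | racemic 4,4-dimethyl-5-[(1E)-4-(trimethylsilyl)but-1-en-3-yn-1-yl]cyclohex-2-en-1-one (1:1 mixture of enantiomers) | C[Si](C)(C)C#C/C=C/[C@H]1CC(=O)C=CC1(C)C.C[Si](C)(C)C#C/C=C/[C@@H]1CC(=O)C=CC1(C)C
F2 | step 4 | racemic trans-4,4,6-trimethyl-5-[(1E)-4-(trimethylsilyl)but-1-en-3-yn-1-yl]cyclohex-2-en-1-one (1:1 mixture of the 5S,6S and 5R,6R forms) | C[Si](C)(C)C#C/C=C/[C@H]1[C@H](C)C(=O)C=CC1(C)C.C[Si](C)(C)C#C/C=C/[C@@H]1[C@@H](C)C(=O)C=CC1(C)C
F3 | step 4 | racemic trans-2,4,4-trimethyl-3-[(1E)-4-(trimethylsilyl)but-1-en-3-yn-1-yl]cyclohexan-1-one (1:1 mixture of the 2S,3S and 2R,3R forms) | C[Si](C)(C)C#C/C=C/[C@H]1[C@H](C)C(=O)CCC1(C)C.C[Si](C)(C)C#C/C=C/[C@@H]1[C@@H](C)C(=O)CCC1(C)C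
F4 | step 4 | racemic all-equatorial 3-[(1E)-but-1-en-3-yn-1-yl]-2,4,4-trimethylcyclohexan-1-ol (1:1 mixture of the 1S,2S,3S and 1R,2R,3R forms) | C#C/C=C/[C@H]1[C@H](C)[C@@H](O)CCC1(C)C.C#C/C=C/[C@@H]1[C@@H](C)[C@H](O)CCC1(C)C
F5 | step 4 | (1R,2R,3R)-3-[(1E)-but-1-en-3-yn-1-yl]-2,4,4-trimethylcyclohexyl acetate | C#C/C=C/[C@@H]1[C@@H](C)[C@H](OC(C)=O)CCC1(C)C
F6 | step 15 | {[(1S,2S,3S)-3-[(1E,3E,5E,7E,9E)-10-chloro-3,7-dimethyldeca-1,3,5,7,9-pentaen-1-yl]-2,4,4-trimethylcyclohexyl]oxy}triethylsilane | Cl/C=C/C=C(C)/C=C/C=C(C)/C=C/[C@H]1[C@H](C)[C@@H](O[Si](CC)(CC)CC)CCC1(C)C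
F7 | step 15 | (4S,5S,6S,4'S,5'S,6'S)-4-{[tert-butyl(dimethyl)silyl]oxy}-4'-[(triethylsilyl)oxy]-5,6,5',6'-tetrahydro-β,β-carotene (all-E) | CC(/C=C/C=C(C)/C=C/[C@H]1[C@H](C)[C@@H](O[Si](C)(C)C(C)(C)C)CCC1(C)C)=C\C=C\C=C(C)\C=C\C=C(C)\C=C\[C@H]1[C@H](C)[C@@H](O[Si](CC)(CC)CC)CCC1(C)C
F8 | step 15 | (4S,5S,6S,4'S,5'S,6'S)-4'-{[tert-butyl(dimethyl)silyl]oxy}-5,6,5',6'-tetrahydro-β,β-caroten-4-ol (all-E; free hydroxyl on ring B of the route) | CC(/C=C/C=C(C)/C=C/[C@H]1[C@H](C)[C@@H](O[Si](C)(C)C(C)(C)C)CCC1(C)C)=C\C=C\C=C(C)\C=C\C=C(C)\C=C\[C@H]1[C@H](C)[C@@H](O)CCC1(C)C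
F9 | step 8 | (1R,2S,3S)-2,4,4-trimethyl-3-[(1E)-4-(trimethylsilyl)but-1-en-3-yn-1-yl]cyclohexan-1-ol | C[Si](C)(C)C#C/C=C/[C@H]1[C@H](C)[C@H](O)CCC1(C)C
F10 | step 8 | (1S,2S,3S)-2,4,4-trimethyl-3-[(1E)-4-(trimethylsilyl)but-1-en-3-yn-1-yl]cyclohexyl 4-nitrobenzoate | C[Si](C)(C)C#C/C=C/[C@H]1[C@H](C)[C@@H](OC(=O)c2ccc(cc2)[N+](=O)[O-])CCC1(C)C
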